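**Plan**

1. Numbering follows the germacranolides: ring C1–C10, lactone carbons C11–C13 (C12=O on O6, C13 the exocyclic methylene), C14 the ester carbon on C10, C15 the methyl on C4. The feature used is that O2, C2, C3, C4(C15), C5 and C6 at the carboxyl level are the six ring atoms of a 4-methyl-5,6-dihydropyran-2-one, a ring that can only hold the cis C4/C5 arrangement later found in the epoxide.
2. Retrosynthetic cuts, in order: the silyl ethers and the O8/O9 acyl groups; C1=C10 (metathesis); C6–C7 together with O6–C12 (allylation and translactonisation), which separates a C1–C6 epoxy aldehyde from a C7–C14 bromomethyl δ-lactone; the epoxide oxygen; C2–C3 and O2–C6 (vinylogous aldol lactonisation).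
3. Forward: the dihydropyranone is made first, epoxidised and opened to the C6 aldehyde; the east δ-lactone is closed by metathesis; the halves are joined at C6–C7 and the acyl group moves from O9 to O6 to give the γ-lactone; the ten-membered ring is closed last at C1=C10.
4. Stereochemistry: C2 from the chiral copper catalyst; C4 and C5 from C2 through the lactone ring (epoxidation trans to the C2 substituent); C8 and C9 from an isopinocampheylborane alkoxyallylation; C7 and C6 from the ring-locked allylzinc (attack anti to the ring substituents, chair transition state), reinforced by Felkin–Anh attack on the epoxy aldehyde; the C1=C10 geometry from ring-closing metathesis (cis ring olefin, ester trans to C2).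

Key step: step 2

Assumption: the copper complex of (S)-Tol-BINAP is taken to deliver the dienolate to the Si face of the enal, and the borane made from (+)-Ipc2BOMe to add to the Re face of 2-bromoacrolein, as the usual facial models predict; should a first run show the opposite sense, the antipodal ligand or borane takes its place.

**Route**

Step 1
Reactants: 1 methyl 3-methylbut-2-enoate
Product: 2 [(1-methoxy-3-methylbuta-1,3-dien-1-yl)oxy]trimethylsilane
Conditions: LDA, THF, −78 °C; TMSCl, −78 °C → rt
Reagents that add atoms: chlorotrimethylsilane C[Si](C)(C)Cl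
Why: Kinetic γ-deprotonation of the senecioate and O-silylation of the lithium dienolate (silyl ketene acetal formation) is the standard route to this dienol ether, whose acetal geometry is irrelevant because silicon is exchanged for copper in the next step.

Step 2
Reactants: 2 [(1-methoxy-3-methylbuta-1,3-dien-1-yl)oxy]trimethylsilane; 3 (E)-but-2-enal
Product: 5 (S)-4-methyl-6-[(E)-prop-1-en-1-yl]-5,6-dihydro-2H-pyran-2-one, via copper aldolate 4 (not isolated)
Conditions: Cu(OTf)2 (10 mol %), (S)-Tol-BINAP (11 mol %), Bu4N[Ph3SiF2] (20 mol %), THF, −78 °C → rt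
Reagents that add atoms: none
Why: Fluoride moves the dienolate from silicon to the bisphosphine copper(I) centre, the copper dienolate adds through its γ-carbon to the aldehyde carbon (C2–C3), and the copper alkoxide 4, in which O2 and the ester are cis across C4=C5, expels methoxide by acyl substitution (O2–C6), the copper methoxide being silylated by the next molecule of 2 to close the cycle. The closest known reaction type is the copper fluoride–bisphosphine-catalysed vinylogous Mukaiyama aldol of crotonate silyl dienolates, which is known to deliver 5,6-dihydropyran-2-ones directly. The one ring is closed by 6-exo-trig attack of the C2 alkoxide on the ester carbonyl, and a six-membered lactone can only contain the cis C4=C5 geometry that the epoxide needs later. The single new stereocentre C2 is controlled by the chiral bisphosphine on copper, which leaves only the Si face of the bound enal open. The step needs γ- over α-attack and 1,2- over 1,4-addition: the β-methyl group hinders the α-carbon, the metal dienolate reacts at the carbonyl carbon, and enals are known substrates for this catalyst type.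

Step 3
Reactants: 5 (S)-4-methyl-6-[(E)-prop-1-en-1-yl]-5,6-dihydro-2H-pyran-2-one
Product: 7 (1R,4S,6R)-6-methyl-4-[(E)-prop-1-en-1-yl]-3,7-dioxabicyclo[4.1.0]heptan-2-one, via sodium glycidate 6 (not isolated)
Conditions: 30% H2O2, NaOH, MeOH, 0 °C; then 2 M HCl (pH 3), rt
Reagents that add atoms: hydrogen peroxide OO
Why: Weitz–Scheffer nucleophilic epoxidation: hydroperoxide adds axially to C4 of the half-chair lactone on the face trans to the pseudo-equatorial propenyl group at C2 and the enolate closes the oxirane on that same face, which sets C4 and C5 from C2 and keeps C3 and C6 cis on the epoxide, while lactone saponified afterwards to the glycidate 6 recloses on acidification.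

Step 4
Reactants: 7 (1R,4S,6R)-6-methyl-4-[(E)-prop-1-en-1-yl]-3,7-dioxabicyclo[4.1.0]heptan-2-one
Product: 8 (2R,3R)-3-[(2S,3E)-2-hydroxypent-3-en-1-yl]-N-methoxy-N,3-dimethyloxirane-2-carboxamide
Conditions: MeNH(OMe)·HCl, i-PrMgCl, THF, −20 °C
Reagents that add atoms: N,O-dimethylhydroxylamine hydrochloride CNOC.Cl
Why: Weinreb aminolysis with the chloromagnesium amide attacks only the acyl carbon C6 at low temperature, so the ring that has done its stereochemical work is opened with the oxirane and all three stereocentres intact and the C2 hydroxyl uncovered.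

Step 5
Reactants: 8 (2R,3R)-3-[(2S,3E)-2-hydroxypent-3-en-1-yl]-N-methoxy-N,3-dimethyloxirane-2-carboxamide
Product: 9 (2R,3R)-3-[(2S,3E)-2-[(tert-butyldimethylsilyl)oxy]pent-3-en-1-yl]-N-methoxy-N,3-dimethyloxirane-2-carboxamide
Conditions: TBSCl, imidazole, DMF, rt
Reagents that add atoms: tert-butyldimethylsilyl chloride CC(C)(C)[Si](C)(C)Cl
Why: Standard silylation of the only hydroxyl group, chosen as TBS so that O2 outlasts the triethylsilyl ether to be placed on O8.

Step 6
Reactants: 9 (2R,3R)-3-[(2S,3E)-2-[(tert-butyldimethylsilyl)oxy]pent-3-en-1-yl]-N-methoxy-N,3-dimethyloxirane-2-carboxamide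
Product: 10 (2R,3R)-3-[(2S,3E)-2-[(tert-butyldimethylsilyl)oxy]pent-3-en-1-yl]-3-methyloxirane-2-carbaldehyde
Conditions: DIBAL-H, THF, −78 °C; aq. Rochelle salt
Reagents that add atoms: none
Why: Weinreb amide reduction stops at the aldehyde because the chelated tetrahedral aluminate collapses only on work-up, the oxirane is inert to DIBAL-H at −78 °C, and the epoxy aldehyde should be used without purification.

Step 7
Reactants: 11 prop-2-enal (acrolein)
Product: 13 2-bromoprop-2-enal, via 2,3-dibromopropanal 12 (not isolated)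
Conditions: Br2, CH2Cl2, −78 → 0 °C; Et3N, 0 °C
Reagents that add atoms: bromine BrBr
Why: Bromine addition to the alkene followed by amine-induced E1cB loss of HBr from the α-position is the established preparation of 2-bromoacrolein.

Step 8
Reactants: 14 prop-2-en-1-ol
Product: 15 3-(methoxymethoxy)prop-1-ene
Conditions: MOMCl, i-Pr2NEt, CH2Cl2, 0 °C → rt
Reagents that add atoms: chloromethyl methyl ether COCCl
Why: O-Alkylation of the alcohol with the reactive chloromethyl ether gives the allyl MOM ether needed for γ-alkoxyallyl metalation.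

Step 9
Reactants: 15 3-(methoxymethoxy)prop-1-ene; 13 2-bromoprop-2-enal
Product: 17 (3R,4S)-2-bromo-4-(methoxymethoxy)hexa-1,5-dien-3-ol, via alkoxyallylborane 16 (not isolated)
Conditions: s-BuLi, THF, −78 °C; (+)-Ipc2BOMe; BF3·OEt2; then 13, −78 °C; NaOH, H2O2, rt
Reagents that add atoms: none
Why: γ-Alkoxyallylboration with a diisopinocampheylborane (Brown allylation): the (Z)-alkoxyallylborane 16 adds through a chair transition state that gives the syn (threo) O8/O9 pair, the isopinocampheyl groups select the Re face of the aldehyde (C9 and with it C8), and the product has O8 as an ether and O9 free, so the two oxygens are told apart from the start.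

Step 10
Reactants: 17 (3R,4S)-2-bromo-4-(methoxymethoxy)hexa-1,5-dien-3-ol
Product: 18 methyl (3S,4S)-3-hydroxy-4-(methoxymethoxy)-2-methylidenehex-5-enoate
Conditions: Pd(PPh3)4 (5 mol %), CO (1 atm), Et3N, MeOH, 50 °C
Reagents that add atoms: carbon monoxide [C-]#[O+]; methanol CO
Why: Palladium-catalysed methoxycarbonylation of the vinyl bromide (oxidative addition, CO insertion, methanolysis of the acylpalladium) installs C14 as the 2-substituted acrylate, with methanol as solvent outcompeting closure of the free hydroxyl to a four-membered lactone.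

Step 11
Reactants: 18 methyl (3S,4S)-3-hydroxy-4-(methoxymethoxy)-2-methylidenehex-5-enoate
Product: 19 methyl (3S,4S)-3-{[2-(bromomethyl)prop-2-enoyl]oxy}-4-(methoxymethoxy)-2-methylidenehex-5-enoate
Conditions: 2-(bromomethyl)acrylic acid, DIC, DMAP (5 mol %), CH2Cl2, −20 → 0 °C
Reagents that add atoms: 2-(bromomethyl)prop-2-enoic acid C=C(CBr)C(=O)O
Why: Steglich esterification acylates the only free hydroxyl (O9) with the acid that brings C11, C12 and C13, run cold and with little DMAP so that the allylic bromide is not quaternised.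

Step 12
Reactants: 19 methyl (3S,4S)-3-{[2-(bromomethyl)prop-2-enoyl]oxy}-4-(methoxymethoxy)-2-methylidenehex-5-enoate
Product: 20 methyl 2-[(2S,3S)-5-(bromomethyl)-3-(methoxymethoxy)-6-oxo-3,6-dihydro-2H-pyran-2-yl]prop-2-enoate
Conditions: Grubbs II (5 mol %), CH2Cl2, 40 °C
Reagents that add atoms: none
Why: Ring-closing metathesis of an acrylate ester of a homoallylic alcohol is the standard entry to 5,6-dihydropyran-2-ones: the carbene formed at the vinyl group can only close the six-membered ring onto the bromomethylacrylate (the C10 acrylate is too close), and the ring locks C8 cis to the carbonyl C12.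

Step 13
Reactants: 20 methyl 2-[(2S,3S)-5-(bromomethyl)-3-(methoxymethoxy)-6-oxo-3,6-dihydro-2H-pyran-2-yl]prop-2-enoate
Product: 21 methyl 2-[(2S,3S)-5-(bromomethyl)-3-hydroxy-6-oxo-3,6-dihydro-2H-pyran-2-yl]prop-2-enoate
Conditions: Me2BBr, CH2Cl2, −78 °C; aq. NaHCO3
Reagents that add atoms: none
Why: Dimethylboron bromide cleaves methoxymethyl ethers at −78 °C without touching esters, the lactone or the allylic bromide, and a bromide reagent cannot scramble the halide; the acetal is removed here because no later intermediate with the epoxide would tolerate it.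

Step 14
Reactants: 21 methyl 2-[(2S,3S)-5-(bromomethyl)-3-hydroxy-6-oxo-3,6-dihydro-2H-pyran-2-yl]prop-2-enoate
Product: 22 methyl 2-[(2S,3S)-5-(bromomethyl)-6-oxo-3-[(triethylsilyl)oxy]-3,6-dihydro-2H-pyran-2-yl]prop-2-enoate
Conditions: TESOTf, 2,6-lutidine, CH2Cl2, −78 °C
Reagents that add atoms: triethylsilyl trifluoromethanesulfonate CC[Si](CC)(CC)OS(=O)(=O)C(F)(F)F
Why: Silylation with the triflate and a hindered base is fast at −78 °C, where 2,6-lutidine does not alkylate, and puts on O8 a poor leaving group that can later be removed in the presence of the TBS ether.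

Step 15
Reactants: 10 (2R,3R)-3-[(2S,3E)-2-[(tert-butyldimethylsilyl)oxy]pent-3-en-1-yl]-3-methyloxirane-2-carbaldehyde; 22 methyl 2-[(2S,3S)-5-(bromomethyl)-6-oxo-3-[(triethylsilyl)oxy]-3,6-dihydro-2H-pyran-2-yl]prop-2-enoate
Product: 25 methyl (3S,4S)-4-{(2S,3S)-2-[(2S,3R)-3-{(2S,3E)-2-[(tert-butyldimethylsilyl)oxy]pent-3-en-1-yl}-3-methyloxiran-2-yl]-4-methylidene-5-oxooxolan-3-yl}-3-hydroxy-2-methylidene-4-[(triethylsilyl)oxy]butanoate, via allylzinc bromide 23 (not isolated), via hydroxy δ-lactone 24 (not isolated)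
Conditions: Zn dust, THF/sat. aq. NH4Cl, 0 °C → rt; then PPTS (cat.), toluene, 45 °C
Reagents that add atoms: none
Why: Zinc Barbier allylation of the Dreiding–Schmidt type: the allylzinc 23 reacts at its ring carbon C7 through a chair transition state in which the ring holds C8 trans to the CH2Zn carbon (an E-type reagent, hence the anti adduct that becomes the trans lactone), the aldehyde approaches the ring face opposite to the cis-disposed OTES and C9 substituents (C7), this pairing coincides with Felkin–Anh attack anti to the epoxide C–O bond (C6, erythro), and mild acid then moves the acyl group from O9 to O6 (δ- to γ-lactone translactonisation), which frees only the C9 hydroxyl.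

Step 16
Reactants: 25 methyl (3S,4S)-4-{(2S,3S)-2-[(2S,3R)-3-{(2S,3E)-2-[(tert-butyldimethylsilyl)oxy]pent-3-en-1-yl}-3-methyloxiran-2-yl]-4-methylidene-5-oxooxolan-3-yl}-3-hydroxy-2-methylidene-4-[(triethylsilyl)oxy]butanoate
Product: 26 methyl (3S,4S)-3-acetoxy-4-{(2S,3S)-2-[(2S,3R)-3-{(2S,3E)-2-[(tert-butyldimethylsilyl)oxy]pent-3-en-1-yl}-3-methyloxiran-2-yl]-4-methylidene-5-oxooxolan-3-yl}-2-methylidene-4-[(triethylsilyl)oxy]butanoate
Conditions: Ac2O, pyridine, CH2Cl2, 0 °C → rt
Reagents that add atoms: acetic anhydride CC(=O)OC(C)=O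
Why: Acetylation of the one free hydroxyl (the allylic C9–OH) in pyridine, without DMAP to avoid SN2′ displacement of the resulting Baylis–Hillman-type acetate, installs the C9 acetate of the target.

Step 17
Reactants: 26 methyl (3S,4S)-3-acetoxy-4-{(2S,3S)-2-[(2S,3R)-3-{(2S,3E)-2-[(tert-butyldimethylsilyl)oxy]pent-3-en-1-yl}-3-methyloxiran-2-yl]-4-methylidene-5-oxooxolan-3-yl}-2-methylidene-4-[(triethylsilyl)oxy]butanoate
Product: 27 methyl (1(10)E,2S,4R,5S,6S,7S,8S,9S)-9-acetoxy-2-[(tert-butyldimethylsilyl)oxy]-4,5-epoxy-8-[(triethylsilyl)oxy]germacra-1(10),11(13)-dien-12,6-olid-14-oate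
Conditions: Hoveyda–Grubbs II (15 mol %), toluene (1 mM), 80 °C
Reagents that add atoms: none
Why: Ring-closing metathesis between the propenyl group (C1) and the 2-substituted acrylate (C10) should give the trisubstituted enoate with loss of propene: medium-ring closure favours the cis ring olefin, which is also the more stable enoate geometry (C2 trans to the ester), the trans lactone and cis epoxide hold the chain folded, and closure onto the C13 methylene is excluded because it would put a bridgehead double bond into an eight-membered ring.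

Step 18
Reactants: 27 methyl (1(10)E,2S,4R,5S,6S,7S,8S,9S)-9-acetoxy-2-[(tert-butyldimethylsilyl)oxy]-4,5-epoxy-8-[(triethylsilyl)oxy]germacra-1(10),11(13)-dien-12,6-olid-14-oate
Product: 28 methyl (1(10)E,2S,4R,5S,6S,7R,8S,9S)-9-acetoxy-2-[(tert-butyldimethylsilyl)oxy]-4,5-epoxy-8-hydroxygermacra-1(10),11(13)-dien-12,6-olid-14-oate
Conditions: HF·pyridine, pyridine, THF, 0 °C
Reagents that add atoms: none
Why: Buffered HF·pyridine removes a triethylsilyl ether far faster than a tert-butyldimethylsilyl ether, so O8 is freed while O2 stays protected, and the weakly acidic medium should neither move the neighbouring acetate nor open the epoxide.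

Step 19
Reactants: 28 methyl (1(10)E,2S,4R,5S,6S,7R,8S,9S)-9-acetoxy-2-[(tert-butyldimethylsilyl)oxy]-4,5-epoxy-8-hydroxygermacra-1(10),11(13)-dien-12,6-olid-14-oate
Product: 29 methyl (1(10)E,2S,4R,5S,6S,7R,8S,9S)-9-acetoxy-2-[(tert-butyldimethylsilyl)oxy]-4,5-epoxy-8-[(2Z)-2-methylbut-2-enoyloxy]germacra-1(10),11(13)-dien-12,6-olid-14-oate
Conditions: angelic acid, 2,4,6-trichlorobenzoyl chloride, Et3N, toluene, rt; then 28, 75 °C
Reagents that add atoms: (Z)-2-methylbut-2-enoic acid (angelic acid) C/C=C(/C)C(=O)O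
Why: Yamaguchi esterification through the mixed anhydride of angelic acid acylates the hindered C8 hydroxyl without Z to E isomerisation of the angelate, the usual way to make this ester next to an existing acyloxy group.

Step 20
Reactants: 29 methyl (1(10)E,2S,4R,5S,6S,7R,8S,9S)-9-acetoxy-2-[(tert-butyldimethylsilyl)oxy]-4,5-epoxy-8-[(2Z)-2-methylbut-2-enoyloxy]germacra-1(10),11(13)-dien-12,6-olid-14-oate
Product: 30 methyl (1(10)E,2S,4R,5S,6S,7R,8S,9S)-9-acetoxy-4,5-epoxy-2-hydroxy-8-[(2Z)-2-methylbut-2-enoyloxy]germacra-1(10),11(13)-dien-12,6-olid-14-oate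
Conditions: HF·pyridine, pyridine, THF, 0 °C → rt
Reagents that add atoms: none
Why: Cleavage of the last silyl ether by buffered, non-basic fluoride should leave the two esters, the epoxide and the α-methylene lactone untouched and give the target.

**Compound list**

1 | methyl 3-methylbut-2-enoate | CC(C)=CC(=O)OC | starting material
2 | [(1-methoxy-3-methylbuta-1,3-dien-1-yl)oxy]trimethylsilane | C=C(C)C=C(OC)O[Si](C)(C)C | intermediate
3 | (E)-but-2-enal | C/C=C/C=O | starting material
4 | copper(I) alkoxide of methyl (2Z,5S,6E)-5-hydroxy-3-methylocta-2,6-dienoate | COC(=O)/C=C(/C)C[C@H]([O-])/C=C/C.[Cu+] | intermediate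
5 | (S)-4-methyl-6-[(E)-prop-1-en-1-yl]-5,6-dihydro-2H-pyran-2-one | O=C1C=C(C)C[C@@H](/C=C/C)O1 | intermediate
6 | sodium (2R,3R)-3-[(2S,3E)-2-hydroxypent-3-en-1-yl]-3-methyloxirane-2-carboxylate | [Na+].[O-]C(=O)[C@@H]1O[C@]1(C)C[C@H](O)/C=C/C | intermediate
7 | (1R,4S,6R)-6-methyl-4-[(E)-prop-1-en-1-yl]-3,7-dioxabicyclo[4.1.0]heptan-2-one | O=C1O[C@H](/C=C/C)C[C@@]2(C)O[C@@H]12 | intermediate
8 | (2R,3R)-3-[(2S,3E)-2-hydroxypent-3-en-1-yl]-N-methoxy-N,3-dimethyloxirane-2-carboxamide | CON(C)C(=O)[C@@H]1O[C@]1(C)C[C@H](O)/C=C/C | intermediate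
9 | (2R,3R)-3-[(2S,3E)-2-[(tert-butyldimethylsilyl)oxy]pent-3-en-1-yl]-N-methoxy-N,3-dimethyloxirane-2-carboxamide | CON(C)C(=O)[C@@H]1O[C@]1(C)C[C@H](O[Si](C)(C)C(C)(C)C)/C=C/C | intermediate
10 | (2R,3R)-3-[(2S,3E)-2-[(tert-butyldimethylsilyl)oxy]pent-3-en-1-yl]-3-methyloxirane-2-carbaldehyde | O=C[C@@H]1O[C@]1(C)C[C@H](O[Si](C)(C)C(C)(C)C)/C=C/C | intermediate
11 | prop-2-enal (acrolein) | C=CC=O | starting material
12 | 2,3-dibromopropanal (racemic) | O=CC(Br)CBr | intermediate
13 | 2-bromoprop-2-enal | C=C(Br)C=O | intermediate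
14 | prop-2-en-1-ol | C=CCO | starting material
15 | 3-(methoxymethoxy)prop-1-ene | C=CCOCOC | intermediate
16 | [(2Z)-3-(methoxymethoxy)prop-2-en-1-yl]diisopinocampheylborane (Ipc groups from (−)-α-pinene) | COCO/C=C\CB([C@H]1C[C@H]2C[C@@H]([C@@H]1C)C2(C)C)[C@H]1C[C@H]2C[C@@H]([C@@H]1C)C2(C)C | intermediate
17 | (3R,4S)-2-bromo-4-(methoxymethoxy)hexa-1,5-dien-3-ol | C=C[C@H](OCOC)[C@@H](O)C(Br)=C | intermediate
18 | methyl (3S,4S)-3-hydroxy-4-(methoxymethoxy)-2-methylidenehex-5-enoate | C=C[C@H](OCOC)[C@@H](O)C(=C)C(=O)OC | intermediate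
19 | methyl (3S,4S)-3-{[2-(bromomethyl)prop-2-enoyl]oxy}-4-(methoxymethoxy)-2-methylidenehex-5-enoate | C=C[C@H](OCOC)[C@@H](OC(=O)C(=C)CBr)C(=C)C(=O)OC | intermediate
20 | methyl 2-[(2S,3S)-5-(bromomethyl)-3-(methoxymethoxy)-6-oxo-3,6-dihydro-2H-pyran-2-yl]prop-2-enoate | O=C1O[C@@H](C(=C)C(=O)OC)[C@@H](OCOC)C=C1CBr | intermediate
21 | methyl 2-[(2S,3S)-5-(bromomethyl)-3-hydroxy-6-oxo-3,6-dihydro-2H-pyran-2-yl]prop-2-enoate | O=C1O[C@@H](C(=C)C(=O)OC)[C@@H](O)C=C1CBr | intermediate
22 | methyl 2-[(2S,3S)-5-(bromomethyl)-6-oxo-3-[(triethylsilyl)oxy]-3,6-dihydro-2H-pyran-2-yl]prop-2-enoate | O=C1O[C@@H](C(=C)C(=O)OC)[C@@H](O[Si](CC)(CC)CC)C=C1CBr | intermediate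
23 | bromo{[(5S,6S)-6-[1-(methoxycarbonyl)ethenyl]-2-oxo-5-[(triethylsilyl)oxy]-5,6-dihydro-2H-pyran-3-yl]methyl}zinc | O=C1O[C@@H](C(=C)C(=O)OC)[C@@H](O[Si](CC)(CC)CC)C=C1C[Zn]Br | intermediate
24 | methyl 2-[(2S,3S,4S)-4-{(S)-hydroxy[(2S,3R)-3-{(2S,3E)-2-[(tert-butyldimethylsilyl)oxy]pent-3-en-1-yl}-3-methyloxiran-2-yl]methyl}-5-methylidene-6-oxo-3-[(triethylsilyl)oxy]oxan-2-yl]prop-2-enoate | C=C1C(=O)O[C@@H](C(=C)C(=O)OC)[C@@H](O[Si](CC)(CC)CC)[C@@H]1[C@H](O)[C@@H]1O[C@]1(C)C[C@H](O[Si](C)(C)C(C)(C)C)/C=C/C | intermediate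
25 | methyl (3S,4S)-4-{(2S,3S)-2-[(2S,3R)-3-{(2S,3E)-2-[(tert-butyldimethylsilyl)oxy]pent-3-en-1-yl}-3-methyloxiran-2-yl]-4-methylidene-5-oxooxolan-3-yl}-3-hydroxy-2-methylidene-4-[(triethylsilyl)oxy]butanoate | C=C1C(=O)O[C@H]([C@@H]2O[C@]2(C)C[C@H](O[Si](C)(C)C(C)(C)C)/C=C/C)[C@H]1[C@H](O[Si](CC)(CC)CC)[C@@H](O)C(=C)C(=O)OC | intermediate
26 | methyl (3S,4S)-3-acetoxy-4-{(2S,3S)-2-[(2S,3R)-3-{(2S,3E)-2-[(tert-butyldimethylsilyl)oxy]pent-3-en-1-yl}-3-methyloxiran-2-yl]-4-methylidene-5-oxooxolan-3-yl}-2-methylidene-4-[(triethylsilyl)oxy]butanoate | C=C1C(=O)O[C@H]([C@@H]2O[C@]2(C)C[C@H](O[Si](C)(C)C(C)(C)C)/C=C/C)[C@H]1[C@H](O[Si](CC)(CC)CC)[C@@H](OC(C)=O)C(=C)C(=O)OC | intermediate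
27 | methyl (1(10)E,2S,4R,5S,6S,7S,8S,9S)-9-acetoxy-2-[(tert-butyldimethylsilyl)oxy]-4,5-epoxy-8-[(triethylsilyl)oxy]germacra-1(10),11(13)-dien-12,6-olid-14-oate (C7 reads S only because the silyl ether changes the CIP ranking) | C=C1C(=O)O[C@H]2[C@H]1[C@H](O[Si](CC)(CC)CC)[C@@H](OC(C)=O)/C(C(=O)OC)=C\[C@@H](O[Si](C)(C)C(C)(C)C)C[C@@]1(C)O[C@@H]21 | intermediate
28 | methyl (1(10)E,2S,4R,5S,6S,7R,8S,9S)-9-acetoxy-2-[(tert-butyldimethylsilyl)oxy]-4,5-epoxy-8-hydroxygermacra-1(10),11(13)-dien-12,6-olid-14-oate | C=C1C(=O)O[C@H]2[C@H]1[C@H](O)[C@@H](OC(C)=O)/C(C(=O)OC)=C\[C@@H](O[Si](C)(C)C(C)(C)C)C[C@@]1(C)O[C@@H]21 | intermediate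
29 | methyl (1(10)E,2S,4R,5S,6S,7R,8S,9S)-9-acetoxy-2-[(tert-butyldimethylsilyl)oxy]-4,5-epoxy-8-[(2Z)-2-methylbut-2-enoyloxy]germacra-1(10),11(13)-dien-12,6-olid-14-oate | C=C1C(=O)O[C@H]2[C@H]1[C@H](OC(=O)/C(C)=C\C)[C@@H](OC(C)=O)/C(C(=O)OC)=C\[C@@H](O[Si](C)(C)C(C)(C)C)C[C@@]1(C)O[C@@H]21 | intermediate
30 | methyl (1(10)E,2S,4R,5S,6S,7R,8S,9S)-9-acetoxy-4,5-epoxy-2-hydroxy-8-[(2Z)-2-methylbut-2-enoyloxy]germacra-1(10),11(13)-dien-12,6-olid-14-oate (CNP0278274.1) | C=C1C(=O)O[C@H]2[C@H]1[C@H](OC(=O)/C(C)=C\C)[C@@H](OC(C)=O)/C(C(=O)OC)=C\[C@@H](O)C[C@@]1(C)O[C@@H]21 | target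

**Step count and risks**

Total steps: 20. Longest linear sequence: 13 steps (step 7, then steps 9 to 20).

Most likely to fail, first: step 17. At the dilution that ring closure needs, the carbene at C1 may engage the hindered 2-substituted acrylate too slowly, so that catalyst decay and intermolecular metathesis consume the diene. The fallback joins C1=C10 first and closes the ring at C6–C7 instead. It sets out from 10 and 22: cross-metathesis at high concentration with 10 in excess (Hoveyda–Grubbs II, CH2Cl2, 40 °C) should give, as other cross-metatheses of 2-substituted acrylates do, the enoate with C2 trans to the ester, the seco aldehyde bromide F1. An intramolecular zinc Barbier reaction of F1 under high dilution, a macrocyclic closure known for ten-membered carbocycles fused to α-methylene lactones, followed by the PPTS translactonisation, should give the ring-closed C9 alcohol F2. Acetylation as in step 16 returns to the route at 27.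

Second: step 15. In the aqueous zinc medium the metal may bridge the aldehyde and epoxide oxygens, which would erode the facial selectivity at C6 and, through the chair, the anti relationship; the allylzinc may also be protonated or lose the C8 silyloxy group before it adds. The fallback replaces the transient allylzinc by an isolated allylboronate. It sets out from 22: zinc insertion in dry THF with in situ trapping by 2-isopropoxy-4,4,5,5-tetramethyl-1,3,2-dioxaborolane should give the pinacol allylboronate F3. Thermal allylboration of 10 with F3 in toluene runs through a closed chair without a metal able to chelate the epoxide and should give 24 after work-up; the PPTS treatment of step 15 converts 24 into 25, where the route is rejoined.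

Third: step 2. The enantiofacial discrimination of the copper catalyst may be insufficient for this small enal, or part of the aldolate may be silylated as an open-chain ester instead of cyclising. The fallback sets C2 by a catalytic acetone-equivalent aldol and forms C4=C5 inside the ring. It sets out from 3: titanium–BINOL-catalysed addition of 2-methoxypropene with acidic work-up should give the hydroxy ketone F4. Esterification with diethylphosphonoacetic acid (DCC, DMAP) gives the phosphonoacetate F5, and an intramolecular Horner–Wadsworth–Emmons reaction (LiCl, DBU, MeCN) closes the lactone and returns to the route at 5.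

**Further compounds**

F1 | step 17 | methyl (2E,4S)-2-[(2S,3S)-5-(bromomethyl)-6-oxo-3-[(triethylsilyl)oxy]-3,6-dihydro-2H-pyran-2-yl]-4-[(tert-butyldimethylsilyl)oxy]-5-[(2R,3R)-3-formyl-2-methyloxiran-2-yl]pent-2-enoate | O=C[C@@H]1O[C@]1(C)C[C@H](O[Si](C)(C)C(C)(C)C)/C=C(C(=O)OC)\[C@@H]1OC(=O)C(CBr)=C[C@@H]1O[Si](CC)(CC)CC
F2 | step 17 | methyl (1(10)E,2S,4R,5S,6S,7S,8S,9S)-2-[(tert-butyldimethylsilyl)oxy]-4,5-epoxy-9-hydroxy-8-[(triethylsilyl)oxy]germacra-1(10),11(13)-dien-12,6-olid-14-oate | C=C1C(=O)O[C@H]2[C@H]1[C@H](O[Si](CC)(CC)CC)[C@@H](O)/C(C(=O)OC)=C\[C@@H](O[Si](C)(C)C(C)(C)C)C[C@@]1(C)O[C@@H]21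
F3 | step 15 | methyl 2-[(2S,3S)-6-oxo-5-[(4,4,5,5-tetramethyl-1,3,2-dioxaborolan-2-yl)methyl]-3-[(triethylsilyl)oxy]-3,6-dihydro-2H-pyran-2-yl]prop-2-enoate | O=C1O[C@@H](C(=C)C(=O)OC)[C@@H](O[Si](CC)(CC)CC)C=C1CB1OC(C)(C)C(C)(C)O1
F4 | step 2 | (4S,5E)-4-hydroxyhept-5-en-2-one | CC(=O)C[C@H](O)/C=C/C
F5 | step 2 | (2E,4S)-6-oxohept-2-en-4-yl 2-(diethoxyphosphoryl)acetate | CCOP(=O)(OCC)CC(=O)O[C@@H](CC(C)=O)/C=C/C
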